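Hippolide C is disconnected at the lactone O–C5 bond of the furan-2(5H)-one ring. C4 of that ring, the β-carbon, carries both the ring CH2 (C5) and the side-chain carbinol carbon; joining the carbinol oxygen to C5 therefore gives an isomer of the target, an (E)-(2R)-2-alkyl-oxetan-3-ylidene acetic acid carrying the complete hydroxymethyl-tetraene chain. In the final step a mild acid lets the carboxyl oxygen displace the oxetane oxygen at the unsubstituted CH2, which closes the butenolide and frees the (R)-carbinol in one isomerisation, with the stereocentre untouched. The precursor is assembled by RAMP-hydrazone alkylation of oxetan-3-one with a C20 allylic bromide, Wittig olefination, desilylation and ester hydrolysis.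

Key step: step 13

Assumption: the RAMP azaenolate is alkylated in the usual sense for SAMP/RAMP hydrazones of cyclic ketones, so RAMP gives R at C2 (SAMP would be used if the sense proved opposite), and the minor diastereomer of 15 is removed by chromatography before hydrolysis.

Step 1
Reactants: 1 (2E,6E)-farnesol
Product: 2 (2E,6E)-farnesal
Conditions: MnO2 (excess), CH2Cl2, rt
Reagents that add atoms: none
Why: Heterogeneous MnO2 oxidation is selective for the allylic alcohol and should leave the 2E geometry and the other trisubstituted alkenes untouched.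

Step 2
Reactants: 2 (2E,6E)-farnesal
Product: 3 (3E,7E)-4,8,12-trimethyltrideca-1,3,7,11-tetraene
Conditions: Ph3PCH3Br, n-BuLi, THF, 0 °C; then 2, 0 °C to rt
Reagents that add atoms: methyltriphenylphosphonium bromide, C[P+](c1ccccc1)(c1ccccc1)c1ccccc1.[Br-]
Why: Wittig methylenation of the enal with the non-stabilised ylide should give the terminal 1,3-diene without disturbing the adjacent E alkene.

Step 3
Reactants: 4 but-2-yne-1,4-diol
Product: 5 4-[(tert-butyldimethylsilyl)oxy]but-2-yn-1-ol
Conditions: TBSCl (limiting), imidazole, DMF, 0 °C to rt; diol in threefold excess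
Reagents that add atoms: tert-butyldimethylsilyl chloride, CC(C)(C)[Si](C)(C)Cl
Why: Silyl ether formation on a symmetrical diol used in excess should give mainly the monoprotected alcohol, which is easily separated from diol and bis-ether.

Step 4
Reactants: 5 4-[(tert-butyldimethylsilyl)oxy]but-2-yn-1-ol
Product: 7 (Z)-4-[(tert-butyldimethylsilyl)oxy]-3-iodobut-2-en-1-ol, via sodium vinylalanate 6 (not isolated)
Conditions: NaAlH2(OCH2CH2OMe)2, THF, 0 °C to rt; then I2, −78 °C to 0 °C
Reagents that add atoms: iodine, II; NaAlH2(OCH2CH2OMe)2, [Na+].COCCO[AlH2-]OCCOC (its sodium, aluminium and alkoxy groups stand in intermediate 6 only)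
Why: Alkoxide-directed trans-hydroalumination delivers hydride to C2 and aluminium to C3 through a five-membered oxaaluminacycle, and iodinolysis with retention should give the (Z)-3-iodoallylic alcohol as one regio- and stereoisomer.

Step 5
Reactants: 3 (3E,7E)-4,8,12-trimethyltrideca-1,3,7,11-tetraene; 7 (Z)-4-[(tert-butyldimethylsilyl)oxy]-3-iodobut-2-en-1-ol
Product: 9 (2E,6E,10E)-3-{[(tert-butyldimethylsilyl)oxy]methyl}-7,11,15-trimethylhexadeca-2,6,10,14-tetraen-1-ol, via B-homofarnesyl-9-BBN 8 (not isolated)
Conditions: 3, 9-BBN, THF, 0 °C to rt; then 7, PdCl2(dppf) (cat.), AsPh3, Cs2CO3, DMF/H2O, rt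
Reagents that add atoms: 9-BBN, B1C2CCCC1CCC2 (its atoms stand in intermediate 8 only)
Why: 9-BBN should hydroborate only the monosubstituted terminal alkene, and the B-alkyl Suzuki–Miyaura coupling of the primary alkylborane with the vinyl iodide proceeds with retention of alkene geometry and tolerates the free hydroxyl.

Step 6
Reactants: 9 (2E,6E,10E)-3-{[(tert-butyldimethylsilyl)oxy]methyl}-7,11,15-trimethylhexadeca-2,6,10,14-tetraen-1-ol
Product: 10 (2E,6E,10E)-1-bromo-3-{[(tert-butyldimethylsilyl)oxy]methyl}-7,11,15-trimethylhexadeca-2,6,10,14-tetraene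
Conditions: CBr4, PPh3, CH2Cl2, −20 °C to 0 °C; used without storage
Reagents that add atoms: carbon tetrabromide, BrC(Br)(Br)Br
Why: The Appel reaction converts the primary allylic alcohol into the bromide under neutral conditions by SN2 displacement of the oxyphosphonium group, leaving silyl ether and alkene geometry intact.

Step 7
Reactants: 11 oxetan-3-one; 12 RAMP, (R)-1-amino-2-(methoxymethyl)pyrrolidine
Product: 13 (2R)-2-(methoxymethyl)-N-(oxetan-3-ylidene)pyrrolidin-1-amine
Conditions: neat, 4 Å molecular sieves, 50 °C
Reagents that add atoms: none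
Why: Hydrazone formation by condensation of the hydrazine with the strained, electrophilic ketone should go to completion once water is removed.

Step 8
Reactants: 13 (2R)-2-(methoxymethyl)-N-(oxetan-3-ylidene)pyrrolidin-1-amine; 10 (2E,6E,10E)-1-bromo-3-{[(tert-butyldimethylsilyl)oxy]methyl}-7,11,15-trimethylhexadeca-2,6,10,14-tetraene
Product: 15 (2R)-N-{(2R)-2-[(2E,6E,10E)-3-{[(tert-butyldimethylsilyl)oxy]methyl}-7,11,15-trimethylhexadeca-2,6,10,14-tetraen-1-yl]oxetan-3-ylidene}-2-(methoxymethyl)pyrrolidin-1-amine, via lithium azaenolate 14 (not isolated)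
Conditions: t-BuLi (1.0 equiv), THF, −78 °C; then 10, −78 °C to rt
Reagents that add atoms: tert-butyllithium, [Li]C(C)(C)C (its lithium stands in intermediate 14 only)
Why: In this SAMP/RAMP-type chiral hydrazone alkylation the methoxymethyl-chelated lithium azaenolate is attacked by the reactive allylic bromide in SN2 fashion on the face left open by the pyrrolidine, which with RAMP should set oxetane C2 as R.

Step 9
Reactants: 15 alkylated RAMP hydrazone (as named in step 8)
Product: 16 (2R)-2-[(2E,6E,10E)-3-{[(tert-butyldimethylsilyl)oxy]methyl}-7,11,15-trimethylhexadeca-2,6,10,14-tetraen-1-yl]oxetan-3-one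
Conditions: sat. aq. (CO2H)2, Et2O, rt; used directly
Reagents that add atoms: water, O
Why: Mild biphasic hydrazone hydrolysis with oxalic acid should release the ketone without enolising the α-stereocentre or harming the silyl ether and oxetane, the auxiliary being recovered from the aqueous phase.

Step 10
Reactants: 16 (2R)-2-alkyloxetan-3-one (as named in step 9); 17 ethyl (triphenylphosphoranylidene)acetate
Product: 18 ethyl (2E)-2-{(2R)-2-[(2E,6E,10E)-3-{[(tert-butyldimethylsilyl)oxy]methyl}-7,11,15-trimethylhexadeca-2,6,10,14-tetraen-1-yl]oxetan-3-ylidene}acetate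
Conditions: CH2Cl2, 0 °C to rt; chromatography to remove any Z isomer
Reagents that add atoms: none
Why: Wittig olefination with the stabilised ylide is fast on the strained ketone under neutral conditions, so the α-stereocentre should not epimerise, and the ester should prefer the side of the unsubstituted ring CH2 (E isomer).

Step 11
Reactants: 18 silyl-protected (E)-alkylidene-oxetane ethyl ester (as named in step 10)
Product: 19 ethyl (2E)-2-{(2R)-2-[(2E,6E,10E)-3-(hydroxymethyl)-7,11,15-trimethylhexadeca-2,6,10,14-tetraen-1-yl]oxetan-3-ylidene}acetate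
Conditions: TBAF, AcOH, THF, 0 °C to rt
Reagents that add atoms: none
Why: Acetic-acid-buffered fluoride desilylation should free the primary allylic alcohol without base-mediated attack on the alkylidene-oxetane ester.

Step 12
Reactants: 19 hydroxy ethyl ester (as named in step 11)
Product: 21 (2E)-2-{(2R)-2-[(2E,6E,10E)-3-(hydroxymethyl)-7,11,15-trimethylhexadeca-2,6,10,14-tetraen-1-yl]oxetan-3-ylidene}acetic acid, via lithium carboxylate 20 (not isolated)
Conditions: LiOH, THF/H2O, 0 °C; then dilute HCl to pH 4–5, 0 °C, cold extraction; used at once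
Reagents that add atoms: lithium hydroxide, [Li+].[OH-] (its oxygen stands in the carboxyl group; its lithium stands in intermediate 20 only)
Why: Ester saponification at low temperature is expected to leave the oxetane untouched, since a carboxylate does not open an unactivated oxetane, and careful acidification then gives the free acid.

Step 13
Reactants: 21 (E)-(2R)-2-alkyl-oxetan-3-ylidene acetic acid (as named in step 12)
Product: 22 hippolide C, 4-[(1R,3E,7E,11E)-1-hydroxy-4-(hydroxymethyl)-8,12,16-trimethylheptadeca-3,7,11,15-tetraen-1-yl]furan-2(5H)-one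
Conditions: (PhO)2P(O)OH (10 mol %), toluene, 45 °C, argon
Reagents that add atoms: none
Why: Proposed new method: the phosphoric acid diester activates the oxetane oxygen by hydrogen bonding or protonation while the carboxyl oxygen, held in the plane of the four-membered ring by the exocyclic E alkene and lying behind the CH2–O bond, displaces that oxygen in an intramolecular SN2 reaction, and proton transfer then gives the neutral lactone and the free carbinol. The closest known reaction type is the acid-promoted isomerisation of saturated oxetane-carboxylic acids to lactones by intramolecular ring opening, together with Brønsted-acid-catalysed intramolecular oxetane openings; its use on a 3-alkylidene-oxetane acid to give a butenolide is the new element. The five-membered ring closes in a 5-exo-tet mode driven by release of oxetane strain, and the ring angles at the attacked carbon (about 90° towards the leaving oxygen and about 105° towards the incoming one) should allow a nearly collinear displacement. No new stereocentre is formed, and the C–O bond at the carbinol carbon is not broken, so the R configuration set in step 8 is retained. The step needs attack at the ring CH2 and not at the substituted CH: the E geometry fixed in step 10 places the carboxyl group beside the CH2 and out of reach of the stereogenic carbon, and the electron-poor alkene disfavours ionisation there. The catalyst is expected to be too weak to ionise the primary allylic alcohol or to protonate the trisubstituted alkenes.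

Compound list

1 | (2E,6E)-farnesol, (2E,6E)-3,7,11-trimethyldodeca-2,6,10-trien-1-ol | CC(C)=CCC/C(C)=C/CC/C(C)=C/CO | starting material
2 | (2E,6E)-farnesal | CC(C)=CCC/C(C)=C/CC/C(C)=C/C=O | intermediate
3 | (3E,7E)-4,8,12-trimethyltrideca-1,3,7,11-tetraene | CC(C)=CCC/C(C)=C/CC/C(C)=C/C=C | intermediate
4 | but-2-yne-1,4-diol | OCC#CCO | starting material
5 | 4-[(tert-butyldimethylsilyl)oxy]but-2-yn-1-ol | OCC#CCO[Si](C)(C)C(C)(C)C | intermediate
6 | sodium vinylalanate, cyclic oxaaluminole ate complex from trans-hydroalumination of 5 (not isolated) | [Na+].COCCO[Al-]1(OCCOC)OC/C=C\1CO[Si](C)(C)C(C)(C)C | intermediate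
7 | (Z)-4-[(tert-butyldimethylsilyl)oxy]-3-iodobut-2-en-1-ol | OC/C=C(\I)CO[Si](C)(C)C(C)(C)C | intermediate
8 | B-[(3E,7E)-4,8,12-trimethyltrideca-3,7,11-trien-1-yl]-9-BBN (not isolated) | CC(C)=CCC/C(C)=C/CC/C(C)=C/CCB1C2CCCC1CCC2 | intermediate
9 | (2E,6E,10E)-3-{[(tert-butyldimethylsilyl)oxy]methyl}-7,11,15-trimethylhexadeca-2,6,10,14-tetraen-1-ol | CC(C)=CCC/C(C)=C/CC/C(C)=C/CC/C(=C\CO)CO[Si](C)(C)C(C)(C)C | intermediate
10 | (2E,6E,10E)-1-bromo-3-{[(tert-butyldimethylsilyl)oxy]methyl}-7,11,15-trimethylhexadeca-2,6,10,14-tetraene | CC(C)=CCC/C(C)=C/CC/C(C)=C/CC/C(=C\CBr)CO[Si](C)(C)C(C)(C)C | intermediate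
11 | oxetan-3-one | O=C1COC1 | starting material
12 | RAMP, (R)-1-amino-2-(methoxymethyl)pyrrolidine | COC[C@H]1CCCN1N | starting material
13 | (2R)-2-(methoxymethyl)-N-(oxetan-3-ylidene)pyrrolidin-1-amine | COC[C@H]1CCCN1N=C1COC1 | intermediate
14 | lithium azaenolate of 13 (not isolated) | COC[C@H]1CCCN1N([Li])C1=COC1 | intermediate
15 | (2R)-N-{(2R)-2-[(2E,6E,10E)-3-{[(tert-butyldimethylsilyl)oxy]methyl}-7,11,15-trimethylhexadeca-2,6,10,14-tetraen-1-yl]oxetan-3-ylidene}-2-(methoxymethyl)pyrrolidin-1-amine (C=N geometry not defined) | CC(C)=CCC/C(C)=C/CC/C(C)=C/CC/C(=C\C[C@H]1OCC1=NN1CCC[C@@H]1COC)CO[Si](C)(C)C(C)(C)C | intermediate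
16 | (2R)-2-[(2E,6E,10E)-3-{[(tert-butyldimethylsilyl)oxy]methyl}-7,11,15-trimethylhexadeca-2,6,10,14-tetraen-1-yl]oxetan-3-one | CC(C)=CCC/C(C)=C/CC/C(C)=C/CC/C(=C\C[C@H]1OCC1=O)CO[Si](C)(C)C(C)(C)C | intermediate
17 | ethyl (triphenylphosphoranylidene)acetate | CCOC(=O)C=P(c1ccccc1)(c1ccccc1)c1ccccc1 | starting material
18 | ethyl (2E)-2-{(2R)-2-[(2E,6E,10E)-3-{[(tert-butyldimethylsilyl)oxy]methyl}-7,11,15-trimethylhexadeca-2,6,10,14-tetraen-1-yl]oxetan-3-ylidene}acetate | CC(C)=CCC/C(C)=C/CC/C(C)=C/CC/C(=C\C[C@@H](O1)/C(=C/C(=O)OCC)C1)CO[Si](C)(C)C(C)(C)C | intermediate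
19 | ethyl (2E)-2-{(2R)-2-[(2E,6E,10E)-3-(hydroxymethyl)-7,11,15-trimethylhexadeca-2,6,10,14-tetraen-1-yl]oxetan-3-ylidene}acetate | CC(C)=CCC/C(C)=C/CC/C(C)=C/CC/C(=C\C[C@@H](O1)/C(=C/C(=O)OCC)C1)CO | intermediate
20 | lithium carboxylate of 21 (not isolated) | [Li+].CC(C)=CCC/C(C)=C/CC/C(C)=C/CC/C(=C\C[C@@H](O1)/C(=C/C(=O)[O-])C1)CO | intermediate
21 | (2E)-2-{(2R)-2-[(2E,6E,10E)-3-(hydroxymethyl)-7,11,15-trimethylhexadeca-2,6,10,14-tetraen-1-yl]oxetan-3-ylidene}acetic acid | CC(C)=CCC/C(C)=C/CC/C(C)=C/CC/C(=C\C[C@@H](O1)/C(=C/C(=O)O)C1)CO | intermediate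
22 | hippolide C, 4-[(1R,3E,7E,11E)-1-hydroxy-4-(hydroxymethyl)-8,12,16-trimethylheptadeca-3,7,11,15-tetraen-1-yl]furan-2(5H)-one | CC(C)=CCC/C(C)=C/CC/C(C)=C/CC/C(=C\C[C@@H](O)C1=CC(=O)OC1)CO | target

Total step count: 13. Longest linear sequence: 10 steps (1 → 2 → 3 → 9 → 10 → 15 → 16 → 18 → 19 → 21 → 22; equally long from 4).

Steps most likely to fail

1. Step 13. The intramolecular displacement may be slow because the conjugated carboxyl group is a weak nucleophile. Forcing it with stronger acid or heat could ionise the allylic C–O bond at the stereocentre, direct attack to the substituted ring carbon, or start cation–olefin reactions of the polyene. Fallback by known chemistry, setting out from bromide 10 (with 12 and 17) and returning at 22: the butenolide is made without the oxetane. Commercial 2,2-dimethyl-1,3-dioxan-5-one is condensed with 12 to the RAMP hydrazone of 2,2-dimethyl-1,3-dioxan-5-one F1. Deprotonation with t-BuLi in THF at −78 °C and alkylation with 10 should give the alkylated dioxanone hydrazone F2, with the same sense of facial control (R at the new centre). Aqueous oxalic acid in Et2O then releases the (4R)-4-alkyl-2,2-dimethyl-1,3-dioxan-5-one F3. Wittig olefination with 17 gives the (E)-alkylidene dioxane ester F4, with the ester on the side of the ring CH2. Warm aqueous acetic acid in THF finally removes the acetonide and the silyl ether, and the freed primary hydroxyl cis to the ester lactonises to 22.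

2. Step 10. Geometric control in the olefination may be poor, because the wide exocyclic angles of the four-membered ring weaken the steric bias between the CH2 side and the substituted side. Fallback, setting out from 16 and returning at 18: the geometry is corrected after the olefination instead of relying on kinetic selectivity. The ethyl (2Z)-alkylidene-oxetane ester F5, separated from 18 by chromatography, is irradiated at 254 nm in degassed hexane to a photostationary E/Z mixture (direct photoisomerisation of the enoate; the isolated trisubstituted alkenes do not absorb). The mixture is re-chromatographed and the E portion rejoins the route as 18; the cycle is repeated as needed.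

3. Step 8. Facial discrimination in the alkylation of the small, flat four-membered azaenolate may be incomplete, which would carry the S antipode forward, and separation of the diastereomers of 15 may be blurred by C=N isomers. Fallback, setting out from 15 and returning at 18: the single enantiomer is obtained by resolution instead of auxiliary control alone. Material of 15 is taken through steps 9 and 10 as planned, and the partly enriched ester 18, which is neutral, stable and carries the enoate chromophore, is resolved by preparative chromatography on a polysaccharide chiral stationary phase. Enantiopure 18 then continues through steps 11–13; no new compound is made.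

Further compounds
F1 | step 13 | (2R)-N-(2,2-dimethyl-1,3-dioxan-5-ylidene)-2-(methoxymethyl)pyrrolidin-1-amine (RAMP hydrazone of 2,2-dimethyl-1,3-dioxan-5-one) | COC[C@H]1CCCN1N=C1COC(C)(C)OC1
F2 | step 13 | (2R)-N-{(4R)-4-[(2E,6E,10E)-3-{[(tert-butyldimethylsilyl)oxy]methyl}-7,11,15-trimethylhexadeca-2,6,10,14-tetraen-1-yl]-2,2-dimethyl-1,3-dioxan-5-ylidene}-2-(methoxymethyl)pyrrolidin-1-amine (C=N geometry not defined) | CC(C)=CCC/C(C)=C/CC/C(C)=C/CC/C(=C\C[C@H]1OC(C)(C)OCC1=NN1CCC[C@@H]1COC)CO[Si](C)(C)C(C)(C)C
F3 | step 13 | (4R)-4-[(2E,6E,10E)-3-{[(tert-butyldimethylsilyl)oxy]methyl}-7,11,15-trimethylhexadeca-2,6,10,14-tetraen-1-yl]-2,2-dimethyl-1,3-dioxan-5-one | CC(C)=CCC/C(C)=C/CC/C(C)=C/CC/C(=C\C[C@H]1OC(C)(C)OCC1=O)CO[Si](C)(C)C(C)(C)C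
F4 | step 13 | ethyl (2E)-2-{(4R)-4-[(2E,6E,10E)-3-{[(tert-butyldimethylsilyl)oxy]methyl}-7,11,15-trimethylhexadeca-2,6,10,14-tetraen-1-yl]-2,2-dimethyl-1,3-dioxan-5-ylidene}acetate | CC(C)=CCC/C(C)=C/CC/C(C)=C/CC/C(=C\C[C@@H](OC(C)(C)OC1)/C1=C/C(=O)OCC)CO[Si](C)(C)C(C)(C)C
F5 | step 10 | ethyl (2Z)-2-{(2R)-2-[(2E,6E,10E)-3-{[(tert-butyldimethylsilyl)oxy]methyl}-7,11,15-trimethylhexadeca-2,6,10,14-tetraen-1-yl]oxetan-3-ylidene}acetate | CC(C)=CCC/C(C)=C/CC/C(C)=C/CC/C(=C\C[C@@H](O1)/C(=C\C(=O)OCC)C1)CO[Si](C)(C)C(C)(C)C
F0 | step 8 | none | none
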